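**Plan**

1. Retrosynthesis: after the three MOM ethers, the C2–C3 bond of ring C is cut as the reverse of an α-ketol shift. The enabling feature is the tertiary α-ketol C3(OH)–C4(=O), whose carbinol carbon C3 carries the ring methylene C2. Moving C2 back onto C4 turns the chromanone into a 3-aroyl-3-hydroxy-2,3-dihydrobenzofuran (ring A fused, ring B on the ketone).
2. That five-membered ketol is cut at the aroyl C–C bond (ring B aryllithium + Weinreb amide), then at the ring A aryl–carbinol bond (Friedel–Crafts hydroxyalkylation of an aryloxypyruvate), then at the aryl ether (mirror-symmetric prenylated phloroglucinol diether + methyl glycidate).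
3. Forward: ring A phenol → aryloxy keto ester → dihydrofuran ring closed enantioselectively → ring B attached → ring enlargement to the pyranone ring C → MOM removal.
4. Stereochemistry: the single stereocentre is set as (S) at the dihydrobenzofuran carbinol by a chiral Cu(OTf)2–bis(oxazoline) catalyst. It is handed on to C3 as (R) by the stereospecific, chelate-controlled 1,2-shift.

Key step: step 12

Remark: the target is read as (3R) (CIP order at C3: OH > C4 > C2 > C1′); MOM = methoxymethyl, prenyl = 3-methylbut-2-en-1-yl.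

**Route**

Step 1
Reactants: 1 phloroglucinol (benzene-1,3,5-triol)
Product: 2 3,5-bis(methoxymethoxy)phenol
Conditions: NaH (2.0 equiv), MOMCl (2.0 equiv), DMF, 0 °C → rt
Reagents that add atoms: chloromethyl methyl ether (MOMCl), COCCl
Why: Williamson etherification of the phenoxide with the hard electrophile MOMCl; the bis-ether should be the main component of a statistical mixture, and recovered mono-ether can be re-submitted.

Step 2
Reactants: 2 3,5-bis(methoxymethoxy)phenol
Product: 3 [3,5-bis(methoxymethoxy)phenoxy]tri(propan-2-yl)silane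
Conditions: NaH (1.1 equiv), THF, 0 °C; i-Pr3SiCl (1.1 equiv), rt
Reagents that add atoms: chlorotri(propan-2-yl)silane, CC(C)[Si](Cl)(C(C)C)C(C)C
Why: O-silylation of the remaining phenoxide; the bulky, non-coordinating silyl ether keeps this oxygen distinct from the other two and does not direct metalation.

Step 3
Reactants: 3 [3,5-bis(methoxymethoxy)phenoxy]tri(propan-2-yl)silane
Product: 5 [3,5-bis(methoxymethoxy)-4-(3-methylbut-2-en-1-yl)phenoxy]tri(propan-2-yl)silane, via aryllithium 4 (not isolated)
Conditions: n-BuLi (1.2 equiv), THF, 0 °C, 1 h; CuI (10 mol%), prenyl bromide (1.3 equiv), −78 °C → rt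
Reagents that add atoms: 1-bromo-3-methylbut-2-ene (prenyl bromide), CC(C)=CCBr
Why: Directed ortho-metalation at the one position flanked by both MOM ethers (cooperative chelation), followed by copper-assisted SN2 allylation, should place the prenyl group between the two future free hydroxyls.

Step 4
Reactants: 5 [3,5-bis(methoxymethoxy)-4-(3-methylbut-2-en-1-yl)phenoxy]tri(propan-2-yl)silane
Product: 6 3,5-bis(methoxymethoxy)-4-(3-methylbut-2-en-1-yl)phenol
Conditions: Bu4NF (1.2 equiv), THF, 0 °C; H2O
Reagents that add atoms: none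
Why: Fluoride cleavage of the aryl silyl ether frees the one phenol that will become the ring oxygen O1; the product has a mirror plane through C1 and C4, so its two free ortho positions are equivalent.

Step 5
Reactants: 6 3,5-bis(methoxymethoxy)-4-(3-methylbut-2-en-1-yl)phenol; 7 methyl oxirane-2-carboxylate (racemic)
Product: 8 methyl 3-[3,5-bis(methoxymethoxy)-4-(3-methylbut-2-en-1-yl)phenoxy]-2-hydroxypropanoate (racemic)
Conditions: 7 (1.5 equiv), Cs2CO3 (0.2 equiv), DMF, 60 °C
Reagents that add atoms: none
Why: Base-catalysed SN2 opening of the glycidic ester by the phenoxide at its unsubstituted carbon gives the aryloxy lactate; its stereocentre is racemic and is removed in the next step.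

Step 6
Reactants: 8 methyl 3-[3,5-bis(methoxymethoxy)-4-(3-methylbut-2-en-1-yl)phenoxy]-2-hydroxypropanoate
Product: 9 methyl 3-[3,5-bis(methoxymethoxy)-4-(3-methylbut-2-en-1-yl)phenoxy]-2-oxopropanoate
Conditions: Dess–Martin periodinane (1.3 equiv), CH2Cl2, 0 °C → rt
Reagents that add atoms: none
Why: Dess–Martin oxidation of a secondary α-hydroxy ester to the α-keto ester; the reagent does not epoxidise the prenyl group or cleave the acetals.

Step 7
Reactants: 9 methyl 3-[3,5-bis(methoxymethoxy)-4-(3-methylbut-2-en-1-yl)phenoxy]-2-oxopropanoate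
Product: 10 methyl (3S)-3-hydroxy-4,6-bis(methoxymethoxy)-5-(3-methylbut-2-en-1-yl)-2,3-dihydro-1-benzofuran-3-carboxylate
Conditions: Cu(OTf)2 (10 mol%), 2,2′-(propane-2,2-diyl)bis[(4R)-4-tert-butyl-4,5-dihydro-1,3-oxazole] (11 mol%), 4 Å molecular sieves, CH2Cl2, −20 → 0 °C
Reagents that add atoms: none
Why: Enantioselective intramolecular Friedel–Crafts hydroxyalkylation, in which the square-planar chelate of divalent copper with the 1,2-dicarbonyl unit is attacked by either of the two equivalent ortho carbons of the trialkoxy-activated arene (5-exo-trig); the tert-butyl groups of the ligand are expected to leave the Re face of the ketone open, which gives the (S)-carbinol, and the sense of induction is to be confirmed and the ligand antipode chosen accordingly.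

Step 8
Reactants: 10 methyl (3S)-3-hydroxy-4,6-bis(methoxymethoxy)-5-(3-methylbut-2-en-1-yl)-2,3-dihydro-1-benzofuran-3-carboxylate
Product: 11 (3S)-3-hydroxy-N-methoxy-N-methyl-4,6-bis(methoxymethoxy)-5-(3-methylbut-2-en-1-yl)-2,3-dihydro-1-benzofuran-3-carboxamide
Conditions: MeNH(OMe)·HCl (3 equiv), i-PrMgCl (7 equiv), THF, −20 → 0 °C
Reagents that add atoms: N,O-dimethylhydroxylamine hydrochloride, CNOC.Cl
Why: Weinreb amide formation from the ester with the magnesium amide of N,O-dimethylhydroxylamine; no bond to the stereocentre is touched.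

Step 9
Reactants: 12 4-chloro-3-methoxyphenol
Product: 13 1-chloro-2-methoxy-4-(methoxymethoxy)benzene
Conditions: NaH (1.1 equiv), MOMCl (1.1 equiv), DMF, 0 °C → rt
Reagents that add atoms: chloromethyl methyl ether (MOMCl), COCCl
Why: Williamson etherification protects the phenol as a MOM ether that also serves as the directing group for the next step.

Step 10
Reactants: 13 1-chloro-2-methoxy-4-(methoxymethoxy)benzene
Product: 15 1-chloro-2-methoxy-4-(methoxymethoxy)-3-(3-methylbut-2-en-1-yl)benzene, via aryllithium 14 (not isolated)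
Conditions: n-BuLi (1.1 equiv), THF, −78 → −20 °C; CuI (10 mol%), prenyl bromide (1.2 equiv), −78 °C → rt
Reagents that add atoms: 1-bromo-3-methylbut-2-ene (prenyl bromide), CC(C)=CCBr
Why: Directed ortho-metalation between the methoxy and MOM ether oxygens, then copper-assisted SN2 prenylation; an aryl chloride is used because it survives butyllithium at low temperature, where a bromide would undergo halogen–lithium exchange.

Step 11
Reactants: 11 (3S)-3-hydroxy-N-methoxy-N-methyl-4,6-bis(methoxymethoxy)-5-(3-methylbut-2-en-1-yl)-2,3-dihydro-1-benzofuran-3-carboxamide; 15 1-chloro-2-methoxy-4-(methoxymethoxy)-3-(3-methylbut-2-en-1-yl)benzene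
Product: 17 [(3S)-3-hydroxy-4,6-bis(methoxymethoxy)-5-(3-methylbut-2-en-1-yl)-2,3-dihydro-1-benzofuran-3-yl][2-methoxy-4-(methoxymethoxy)-3-(3-methylbut-2-en-1-yl)phenyl]methanone, via aryllithium 16 (not isolated)
Conditions: 15 (1.6 equiv), Li powder, 4,4′-di-tert-butylbiphenyl (5 mol%), THF, −78 °C, cannulated off excess Li; 11 pre-treated with LiN(SiMe3)2 (1.05 equiv), THF, −78 °C; combined, −78 → −20 °C; H2O
Reagents that add atoms: none
Why: Arene-catalysed reductive lithiation of the aryl chloride gives the aryllithium, which adds once to the Weinreb amide (held as its lithium alkoxide) because the chelated tetrahedral intermediate collapses only on work-up; the carbinol stereocentre is not involved.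

Step 12
Reactants: 17 [(3S)-3-hydroxy-4,6-bis(methoxymethoxy)-5-(3-methylbut-2-en-1-yl)-2,3-dihydro-1-benzofuran-3-yl][2-methoxy-4-(methoxymethoxy)-3-(3-methylbut-2-en-1-yl)phenyl]methanone
Product: 18 (3R)-3-hydroxy-3-[2-methoxy-4-(methoxymethoxy)-3-(3-methylbut-2-en-1-yl)phenyl]-5,7-bis(methoxymethoxy)-6-(3-methylbut-2-en-1-yl)-2,3-dihydro-4H-chromen-4-one
Conditions: Al(OtBu)3 (1.2 equiv), toluene, 90 °C; aq potassium sodium tartrate
Reagents that add atoms: none
Why: α-Ketol (acyloin) rearrangement run as a ring enlargement: 17 is converted into its aluminium alkoxide, aluminium also binds the aroyl oxygen, and the ring methylene C2 migrates with its bonding pair from the carbinol carbon to the carbonyl carbon while the carbinol carbon becomes the C4 ketone. The closest known reaction type is the Lewis-acid- or alkoxide-mediated enlargement of 1-acylcycloalkanols to 2-hydroxycycloalkanones, as in the D-homoannulation of 17-hydroxy-20-keto steroids. Ring C is not closed by an exo or endo attack but grows out of the dihydrofuran ring by a suprafacial 1,2-shift within the five-membered O–C–C–O chelate, which makes the new C2–C3 bond. The new stereocentre C3 is set by the existing carbinol centre: in the syn-periplanar chelate the methylene lies over one face of the carbonyl group only, so that (S)-17 should give (R)-18 while the old centre is spent as it turns into the sp2 carbon C4. The step needs migration of the methylene rather than of the ring A carbon and no loss of water to the benzofuran; the first is secured thermodynamically, since 18 loses the strain of the five-membered ring and gains a ketone held coplanar with the trioxygenated ring A, and the second by the non-acidic alkoxide medium. Should the ring A carbon shift first, the less stable 4-aryl-4-hydroxychroman-3-one can return or pass on ring B by the same chelated shift, and both ways end in 18 with the same configuration.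

Step 13
Reactants: 18 (3R)-3-hydroxy-3-[2-methoxy-4-(methoxymethoxy)-3-(3-methylbut-2-en-1-yl)phenyl]-5,7-bis(methoxymethoxy)-6-(3-methylbut-2-en-1-yl)-2,3-dihydro-4H-chromen-4-one
Product: 19 (3R)-3,5,7-trihydroxy-3-[4-hydroxy-2-methoxy-3-(3-methylbut-2-en-1-yl)phenyl]-6-(3-methylbut-2-en-1-yl)-2,3-dihydro-4H-chromen-4-one
Conditions: conc. HCl (cat.), MeOH, 25 → 40 °C
Reagents that add atoms: none
Why: Acid-catalysed acetal exchange with methanol removes the three MOM groups under mild conditions; the tertiary carbinol is α to a ketone and should not ionise, so the stereocentre is untouched.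

**Compound list**

1 | phloroglucinol (benzene-1,3,5-triol) | Oc1cc(O)cc(O)c1 | starting material
2 | 3,5-bis(methoxymethoxy)phenol | Oc1cc(OCOC)cc(OCOC)c1 | intermediate
3 | [3,5-bis(methoxymethoxy)phenoxy]tri(propan-2-yl)silane | CC(C)[Si](Oc1cc(OCOC)cc(OCOC)c1)(C(C)C)C(C)C | intermediate
4 | [2,6-bis(methoxymethoxy)-4-(triisopropylsilyloxy)phenyl]lithium | [Li]c1c(OCOC)cc(O[Si](C(C)C)(C(C)C)C(C)C)cc1OCOC | intermediate
5 | [3,5-bis(methoxymethoxy)-4-(3-methylbut-2-en-1-yl)phenoxy]tri(propan-2-yl)silane | CC(C)=CCc1c(OCOC)cc(O[Si](C(C)C)(C(C)C)C(C)C)cc1OCOC | intermediate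
6 | 3,5-bis(methoxymethoxy)-4-(3-methylbut-2-en-1-yl)phenol | CC(C)=CCc1c(OCOC)cc(O)cc1OCOC | intermediate
7 | methyl oxirane-2-carboxylate (racemic) | COC(=O)C1CO1 | starting material
8 | methyl 3-[3,5-bis(methoxymethoxy)-4-(3-methylbut-2-en-1-yl)phenoxy]-2-hydroxypropanoate (racemic) | COC(=O)C(O)COc1cc(OCOC)c(CC=C(C)C)c(OCOC)c1 | intermediate
9 | methyl 3-[3,5-bis(methoxymethoxy)-4-(3-methylbut-2-en-1-yl)phenoxy]-2-oxopropanoate | COC(=O)C(=O)COc1cc(OCOC)c(CC=C(C)C)c(OCOC)c1 | intermediate
10 | methyl (3S)-3-hydroxy-4,6-bis(methoxymethoxy)-5-(3-methylbut-2-en-1-yl)-2,3-dihydro-1-benzofuran-3-carboxylate | O[C@]1(C(=O)OC)COc2cc(OCOC)c(CC=C(C)C)c(OCOC)c21 | intermediate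
11 | (3S)-3-hydroxy-N-methoxy-N-methyl-4,6-bis(methoxymethoxy)-5-(3-methylbut-2-en-1-yl)-2,3-dihydro-1-benzofuran-3-carboxamide | O[C@]1(C(=O)N(C)OC)COc2cc(OCOC)c(CC=C(C)C)c(OCOC)c21 | intermediate
12 | 4-chloro-3-methoxyphenol | COc1cc(O)ccc1Cl | starting material
13 | 1-chloro-2-methoxy-4-(methoxymethoxy)benzene | COCOc1ccc(Cl)c(OC)c1 | intermediate
14 | [3-chloro-2-methoxy-6-(methoxymethoxy)phenyl]lithium | [Li]c1c(OCOC)ccc(Cl)c1OC | intermediate
15 | 1-chloro-2-methoxy-4-(methoxymethoxy)-3-(3-methylbut-2-en-1-yl)benzene | COCOc1ccc(Cl)c(OC)c1CC=C(C)C | intermediate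
16 | [2-methoxy-4-(methoxymethoxy)-3-(3-methylbut-2-en-1-yl)phenyl]lithium | [Li]c1ccc(OCOC)c(CC=C(C)C)c1OC | intermediate
17 | [(3S)-3-hydroxy-4,6-bis(methoxymethoxy)-5-(3-methylbut-2-en-1-yl)-2,3-dihydro-1-benzofuran-3-yl][2-methoxy-4-(methoxymethoxy)-3-(3-methylbut-2-en-1-yl)phenyl]methanone | O[C@]1(C(=O)c2ccc(OCOC)c(CC=C(C)C)c2OC)COc2cc(OCOC)c(CC=C(C)C)c(OCOC)c21 | intermediate
18 | (3R)-3-hydroxy-3-[2-methoxy-4-(methoxymethoxy)-3-(3-methylbut-2-en-1-yl)phenyl]-5,7-bis(methoxymethoxy)-6-(3-methylbut-2-en-1-yl)-2,3-dihydro-4H-chromen-4-one | COc1c([C@@]2(O)COc3cc(OCOC)c(CC=C(C)C)c(OCOC)c3C2=O)ccc(OCOC)c1CC=C(C)C | intermediate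
19 | (3R)-3,5,7-trihydroxy-3-[4-hydroxy-2-methoxy-3-(3-methylbut-2-en-1-yl)phenyl]-6-(3-methylbut-2-en-1-yl)-2,3-dihydro-4H-chromen-4-one | COc1c([C@@]2(O)COc3cc(O)c(CC=C(C)C)c(O)c3C2=O)ccc(O)c1CC=C(C)C | target

**Step count and risks**

Total step count: 13. Longest linear sequence: 11 steps (steps 1–8 and 11–13).

Steps most likely to fail:

1. Step 7 (enantioselective Friedel–Crafts closure). What may go wrong: poor facial selectivity in the attack of the arene on the chelated ketone, so that the carbinol is formed with low enantiomeric purity. Fallback, from 9 back to 11: 9 would be cyclised with Cu(OTf)2 and achiral 2,2′-bipyridine to racemic methyl 3-hydroxy-4,6-bis(methoxymethoxy)-5-(3-methylbut-2-en-1-yl)-2,3-dihydro-1-benzofuran-3-carboxylate F1. Saponification with LiOH would give the racemic 3-hydroxy-4,6-bis(methoxymethoxy)-5-(3-methylbut-2-en-1-yl)-2,3-dihydro-1-benzofuran-3-carboxylic acid F2. Classical resolution by crystallisation of its salt with 1-phenylethylamine (whichever enantiomer gives the less soluble salt of the wanted acid) and acidification would give the (3S)-acid F3. Carbodiimide coupling of F3 with N,O-dimethylhydroxylamine would return the route to 11.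

2. Step 12 (α-ketol ring enlargement). What may go wrong: migration of the ring A carbon with stalling at the isomeric ketol, or leakage through a non-chelated transition state with loss of stereochemical fidelity. Fallback, from 6 and 15 back to 18, closing ring C by a different bond with known chemistry:
   - Phenol 6 would be ortho-formylated (MgCl2, Et3N, paraformaldehyde, MeCN, reflux) to 2-hydroxy-4,6-bis(methoxymethoxy)-5-(3-methylbut-2-en-1-yl)benzaldehyde F4.
   - Aryllithium 16 (from 15 as in step 11) would be acylated with 2-chloro-N-methoxy-N-methylacetamide to 2-chloro-1-[2-methoxy-4-(methoxymethoxy)-3-(3-methylbut-2-en-1-yl)phenyl]ethan-1-one F5.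
   - O-Alkylation of F4 with F5 (K2CO3, acetone) would give 2-{2-[2-methoxy-4-(methoxymethoxy)-3-(3-methylbut-2-en-1-yl)phenyl]-2-oxoethoxy}-4,6-bis(methoxymethoxy)-5-(3-methylbut-2-en-1-yl)benzaldehyde F6.
   - An enantioselective intramolecular crossed benzoin reaction of F6 would give 18. The catalyst would be the carbene from cis-2-(pentafluorophenyl)-5a,10b-dihydro-4H,6H-indeno[2,1-b][1,2,4]triazolo[4,3-d][1,4]oxazin-2-ium tetrafluoroborate (the enantiomer that delivers the (R)-carbinol) with Et3N in toluene.

3. Step 11 (reductive lithiation and ketone formation). What may go wrong: reductive cleavage of ether groups or premature protonation of the aryllithium during the lithium–arene reduction. Fallback, from 11 back to 17, making the ring B nucleophile by directed ortho-lithiation instead: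
   - Purchased resorcinol F7 would be converted (NaH, MOMCl) into 1,3-bis(methoxymethoxy)benzene F8.
   - F8 would be lithiated between the two ethers to [2,6-bis(methoxymethoxy)phenyl]lithium F9 and prenylated (CuI, prenyl bromide) to 1,3-bis(methoxymethoxy)-2-(3-methylbut-2-en-1-yl)benzene F10.
   - A second lithiation (n-BuLi, TMEDA) ortho to one MOM ether would give [2,4-bis(methoxymethoxy)-3-(3-methylbut-2-en-1-yl)phenyl]lithium F11.
   - Addition of F11 to the lithium alkoxide of 11 would give [(3S)-3-hydroxy-4,6-bis(methoxymethoxy)-5-(3-methylbut-2-en-1-yl)-2,3-dihydro-1-benzofuran-3-yl][2,4-bis(methoxymethoxy)-3-(3-methylbut-2-en-1-yl)phenyl]methanone F12.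
   - The MOM ether ortho to the ketone would be removed selectively (cat. HCl, MeOH, 0 °C, carbonyl-assisted) to [(3S)-3-hydroxy-4,6-bis(methoxymethoxy)-5-(3-methylbut-2-en-1-yl)-2,3-dihydro-1-benzofuran-3-yl][2-hydroxy-4-(methoxymethoxy)-3-(3-methylbut-2-en-1-yl)phenyl]methanone F13.
   - Mitsunobu methylation of F13 (MeOH, PPh3, diisopropyl azodicarboxylate) would give 17.

Further compounds
F1 | step 7 | racemic methyl 3-hydroxy-4,6-bis(methoxymethoxy)-5-(3-methylbut-2-en-1-yl)-2,3-dihydro-1-benzofuran-3-carboxylate | COC(=O)C1(O)COc2cc(OCOC)c(CC=C(C)C)c(OCOC)c21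
F2 | step 7 | racemic 3-hydroxy-4,6-bis(methoxymethoxy)-5-(3-methylbut-2-en-1-yl)-2,3-dihydro-1-benzofuran-3-carboxylic acid | OC(=O)C1(O)COc2cc(OCOC)c(CC=C(C)C)c(OCOC)c21
F3 | step 7 | (3S)-3-hydroxy-4,6-bis(methoxymethoxy)-5-(3-methylbut-2-en-1-yl)-2,3-dihydro-1-benzofuran-3-carboxylic acid | O[C@]1(C(=O)O)COc2cc(OCOC)c(CC=C(C)C)c(OCOC)c21
F4 | step 12 | 2-hydroxy-4,6-bis(methoxymethoxy)-5-(3-methylbut-2-en-1-yl)benzaldehyde | O=Cc1c(O)cc(OCOC)c(CC=C(C)C)c1OCOC
F5 | step 12 | 2-chloro-1-[2-methoxy-4-(methoxymethoxy)-3-(3-methylbut-2-en-1-yl)phenyl]ethan-1-one | O=C(CCl)c1ccc(OCOC)c(CC=C(C)C)c1OC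
F6 | step 12 | 2-{2-[2-methoxy-4-(methoxymethoxy)-3-(3-methylbut-2-en-1-yl)phenyl]-2-oxoethoxy}-4,6-bis(methoxymethoxy)-5-(3-methylbut-2-en-1-yl)benzaldehyde | O=Cc1c(OCC(=O)c2ccc(OCOC)c(CC=C(C)C)c2OC)cc(OCOC)c(CC=C(C)C)c1OCOC
F7 | step 11 | resorcinol (benzene-1,3-diol, purchased) | Oc1cccc(O)c1
F8 | step 11 | 1,3-bis(methoxymethoxy)benzene | COCOc1cccc(OCOC)c1
F9 | step 11 | [2,6-bis(methoxymethoxy)phenyl]lithium | [Li]c1c(OCOC)cccc1OCOC
F10 | step 11 | 1,3-bis(methoxymethoxy)-2-(3-methylbut-2-en-1-yl)benzene | COCOc1cccc(OCOC)c1CC=C(C)C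
F11 | step 11 | [2,4-bis(methoxymethoxy)-3-(3-methylbut-2-en-1-yl)phenyl]lithium | [Li]c1ccc(OCOC)c(CC=C(C)C)c1OCOC
F12 | step 11 | [(3S)-3-hydroxy-4,6-bis(methoxymethoxy)-5-(3-methylbut-2-en-1-yl)-2,3-dihydro-1-benzofuran-3-yl][2,4-bis(methoxymethoxy)-3-(3-methylbut-2-en-1-yl)phenyl]methanone | O[C@]1(C(=O)c2ccc(OCOC)c(CC=C(C)C)c2OCOC)COc2cc(OCOC)c(CC=C(C)C)c(OCOC)c21
F13 | step 11 | [(3S)-3-hydroxy-4,6-bis(methoxymethoxy)-5-(3-methylbut-2-en-1-yl)-2,3-dihydro-1-benzofuran-3-yl][2-hydroxy-4-(methoxymethoxy)-3-(3-methylbut-2-en-1-yl)phenyl]methanone | O[C@]1(C(=O)c2ccc(OCOC)c(CC=C(C)C)c2O)COc2cc(OCOC)c(CC=C(C)C)c(OCOC)c21
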